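Remark on the chemistry: ring A is numbered from the aroyl-bearing carbon (C1) through C2 (OH) and C4 (OMe) to C5 (propyl chain). Ring B is the benzoyl ring and ring C the ring at the end of the chain. Compound 13 carries chroman numbering. It is assumed that aryl tert-butyl ethers survive the neutral thermal conditions of step 8.

## Analysis of the target

Compound 16 is an open-chain 1,3-diarylpropane whose ring A also carries a 4-hydroxybenzoyl group, so the only rings are three benzene rings joined by a ketone carbon and a three-carbon chain. It has no stereocentre, and the single centre that the route creates on the way is removed again. Ring A is 1,2,4,5-tetrasubstituted, with each of its two carbon substituents ortho to one oxygen and para to the other. The sensitive groups are three free phenols, one aryl methyl ether that must outlast the final deprotection, and an electron-rich diaryl ketone that can be reduced under forcing hydrogenation. The difficulty is one of differentiation: of four phenolic oxygens only the C4 oxygen is methylated, and the C2 hydroxyl, hydrogen-bonded to the ketone, must stay free. The strategy rests on the relation between the C4 oxygen, C5 and the chain. The chain leaves ring A ortho to the C4 oxygen and ends at the para-oxygenated ring C, which is the skeleton of a flavan opened between O1 and C2. The unit C4–O/C5/first chain carbon is therefore an ortho-quinone methide, and the rest of the chain with ring C is a styrene. The same ring marks the C4 oxygen as the only one that is set free, unchelated, when the chroman is opened.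

## Retrosynthetic reasoning

The two phenols of rings B and C are the last groups to be unmasked. Cutting their O–C(tert-butyl) bonds leads from 16 to the bis(tert-butyl ether) 15. Acid removes these ethers without touching the methyl ether or the ketone, and they are inert to every earlier step, hydrogenation and base included.

The O–CH3 bond at C4 is cut next, which gives the diol 14. With rings B and C capped, 14 has only two phenols, and the C2 hydroxyl is locked in a hydrogen bond to the ketone. The forward methylation therefore has a single reactive site and needs no further protecting group.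

The C4 oxygen of 14 is then reconnected to the benzylic carbon at the ring C end of the chain, which gives the 2-arylchroman 13. This is the central move, because it turns a flexible chain into a ring that a cycloaddition can build and makes the ring oxygen the internal protecting group of the C4 oxygen. The forward reaction is a hydrogenolysis of the cyclic benzyl aryl ether. It must cleave the O1–C2 bond and leave the deactivated ketone alone.

In 13 the bonds C3–C4 and O1–C2 are cut together. This returns the styrene 11 and the ortho-quinone methide 12, which is generated by thermal dehydration of the hydroxymethyl phenol 10. The cut is made here and not at the ketone because it forms the chain bond next to ring A and defines the role of the C4 oxygen in one event. The forward reaction has to form 12 in the presence of 11, with 2-aryl regiochemistry. The stereocentre at C2 does not matter.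

The triol 10 is traced back through the benzylic alcohol 9 to the fully protected ketone 8, with allyl ethers on the two phenols and a silyl ether on the benzylic alcohol. These groups are chosen because they withstand an aryllithium and an oxidation. They are also removed by fluoride and by zerovalent palladium, neither of which harms the tert-butyl ether or ionises the benzylic alcohol.

The ketone 8 is taken back to the diaryl carbinol 7, and the bond between ring A and the carbinol carbon is cut. This gives the aldehyde 5 and the aryllithium 6, which comes from the bromide 4 by bromine–lithium exchange. Ring A is made the nucleophile because a bromine already stands at that position in the commercial aldehyde 1.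

Functional-group changes then lead from 4 through the alcohol 3 and the bis(allyl ether) 2 to 1. The formyl group of 1 becomes the hydroxymethyl group of the quinone methide precursor, and the bromine marks the future ketone position.

## Alternatives that were turned down

Alternative 1: Both bonds to the ketone carbon are cut. In the forward step the ring A aryl iodide A1, carbon monoxide A3 and the boronic acid A2 are joined under palladium catalysis with a carbonate base to give the tris(benzyl ether) A4, and hydrogenolytic debenzylation would then give 16.
- For it: the ketone is made late and convergently. It also meets a reducing step only during the fast cleavage of aryl benzyl ethers, which is gentler than the chroman opening of the chosen route, so on this point the alternative is stronger.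
- Against it: A1 must already contain the whole diarylpropane chain and the differentiated C2 and C4 oxygens, so the two structural problems of the target are moved into the fragment synthesis rather than solved. A1 is also an electron-rich iodide with an ortho alkoxy group, for which insertion of A3 competes poorly with direct biaryl coupling unless the gas is used under pressure.
- Comparison: the step count is not lower once the chain and the oxygen pattern of A1 are built. The chosen strategy gives the chain bond and the distinction between the ring A oxygens in one ring-forming step.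

Alternative 2: The carbonyl–ring B bond and the CH2–ring C bond are cut. In the forward step two equivalents of the arylzinc bromide A6 couple with the thioester and the primary bromide of the ring A fragment A5 under a palladium N-heterocyclic carbene catalyst, giving the tris(methoxymethyl ether) A7.
- For it: it uses the fact that rings B and C are the same aryl group and installs both in one flask. No hydrogenation is needed at any stage, and the final acid deprotection is as safe as in the chosen route. In convergence and in freedom from the ketone-reduction risk this alternative is stronger.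
- Against it: one catalyst has to carry out an acyl C–S coupling and an sp3 C–Br coupling at useful rates. The second is slower and open to β-hydride elimination, so mono-coupled and eliminated material is to be expected. A5, with a thioester, a bromopropyl chain and two differently capped oxygens on one ring, needs a synthesis of its own of about the same length as the route to 10.
- Comparison: the chosen strategy relies at its key step on a single established reaction type, and the substrate structure decides which ring A oxygen is methylated.

Alternative 3: Ring A is cut at C1–C2 and C5–C6. In the forward step the chain-bearing silyloxy diene A8 adds to the terminal ynone A9, and the adduct aromatises by elimination of one methoxy group and of the silyl group to the bis(benzyl ether) A10.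
- For it: the free C2 hydroxyl and the C4 methyl ether come straight from the substitution of A8, so no selective methylation is needed. On this point it is stronger than the chosen route.
- Against it: A8 carries the chain at its nucleophilic terminus, which slows the initial conjugate attack and weakens regiocontrol. It is also a moisture-sensitive ketene acetal that must be made as one geometric isomer by γ-deprotonation of a β-methoxy enoate. A9 is prone to polymerisation and to simple conjugate addition without ring closure. The end still requires hydrogenolytic debenzylation next to the ketone.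
- Comparison: the overall step count is similar. The chosen strategy works with stable aromatic intermediates throughout and confines its uncertainty to one thermal step that has a low-temperature fallback.

Key step: step 8

## Route

Step 1
Reactants: 1 5-bromo-2,4-dihydroxybenzaldehyde
Product: 2 5-bromo-2,4-bis(prop-2-en-1-yloxy)benzaldehyde
Conditions: allyl bromide (2.5 equiv), K2CO3, DMF, 60 °C
Reagents that add atoms: allyl bromide (3-bromoprop-1-ene), C=CCBr
Why: Williamson ether synthesis; excess halide and gentle heating should alkylate the chelated C2 hydroxyl as well as the free one, and allyl ethers tolerate the hydride, organolithium and oxidation steps that follow.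

Step 2
Reactants: 2 5-bromo-2,4-bis(prop-2-en-1-yloxy)benzaldehyde
Product: 3 [5-bromo-2,4-bis(prop-2-en-1-yloxy)phenyl]methanol
Conditions: NaBH4, MeOH–THF, 0 °C
Reagents that add atoms: none
Why: Borohydride reduction of an aromatic aldehyde; aryl bromide and allyl ethers are inert, and with both phenols capped the electron-rich benzylic alcohol should be stable to isolation.

Step 3
Reactants: 3 [5-bromo-2,4-bis(prop-2-en-1-yloxy)phenyl]methanol
Product: 4 {[5-bromo-2,4-bis(prop-2-en-1-yloxy)phenyl]methoxy}(tert-butyl)dimethylsilane
Conditions: TBSCl, imidazole, DMF, rt
Reagents that add atoms: tert-butyl(chloro)dimethylsilane (TBSCl), CC(C)(C)[Si](C)(C)Cl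
Why: Standard silylation of a primary alcohol; it removes the acidic proton before the organolithium step, and a benzylic silyl ether, unlike an aryl silyl ether ortho to lithium, cannot migrate to carbon.

Step 4
Reactants: 4 {[5-bromo-2,4-bis(prop-2-en-1-yloxy)phenyl]methoxy}(tert-butyl)dimethylsilane; 5 4-(tert-butoxy)benzaldehyde
Product: 7 rac-[5-({[tert-butyl(dimethyl)silyl]oxy}methyl)-2,4-bis(prop-2-en-1-yloxy)phenyl][4-(tert-butoxy)phenyl]methanol, via aryllithium 6 (not isolated)
Conditions: n-BuLi, THF, −78 °C; then 5, −78 → −20 °C; aq. NH4Cl
Reagents that add atoms: none
Why: Bromine–lithium exchange on an electron-rich aryl bromide followed by 1,2-addition to a non-enolisable aldehyde; keeping 6 at −78 °C until the aldehyde is added should prevent anionic attack on the neighbouring allyl ether, and the new carbinol centre is racemic and is lost in step 5.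

Step 5
Reactants: 7 rac-[5-({[tert-butyl(dimethyl)silyl]oxy}methyl)-2,4-bis(prop-2-en-1-yloxy)phenyl][4-(tert-butoxy)phenyl]methanol
Product: 8 [5-({[tert-butyl(dimethyl)silyl]oxy}methyl)-2,4-bis(prop-2-en-1-yloxy)phenyl][4-(tert-butoxy)phenyl]methanone
Conditions: activated MnO2 (excess), CH2Cl2, rt
Reagents that add atoms: none
Why: MnO2 oxidation of a doubly benzylic, electron-rich secondary alcohol; silyl ether, allyl ethers and tert-butyl ether are untouched under these neutral conditions.

Step 6
Reactants: 8 [5-({[tert-butyl(dimethyl)silyl]oxy}methyl)-2,4-bis(prop-2-en-1-yloxy)phenyl][4-(tert-butoxy)phenyl]methanone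
Product: 9 [4-(tert-butoxy)phenyl][5-(hydroxymethyl)-2,4-bis(prop-2-en-1-yloxy)phenyl]methanone
Conditions: Bu4NF (TBAF), THF, 0 °C → rt
Reagents that add atoms: none
Why: Fluoride-mediated desilylation; it is done while the phenols are still capped, so the freed benzylic alcohol has no ortho or para hydroxyl that could expel it.

Step 7
Reactants: 9 [4-(tert-butoxy)phenyl][5-(hydroxymethyl)-2,4-bis(prop-2-en-1-yloxy)phenyl]methanone
Product: 10 [4-(tert-butoxy)phenyl][2,4-dihydroxy-5-(hydroxymethyl)phenyl]methanone
Conditions: Pd(PPh3)4 (cat.), morpholine, THF, rt; buffered work-up at pH 5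
Reagents that add atoms: none
Why: Tsuji–Trost deallylation; both aryloxy groups are ortho or para to the ketone and so are good leaving groups for π-allyl formation, morpholine takes up the allyl groups, and the near-neutral room-temperature conditions spare the tert-butyl ether and the benzylic alcohol.

Step 8
Reactants: 10 [4-(tert-butoxy)phenyl][2,4-dihydroxy-5-(hydroxymethyl)phenyl]methanone; 11 1-(tert-butoxy)-4-ethenylbenzene
Product: 13 rac-[4-(tert-butoxy)phenyl]{2-[4-(tert-butoxy)phenyl]-7-hydroxy-3,4-dihydro-2H-chromen-6-yl}methanone, via ortho-quinone methide 12 (not isolated)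
Conditions: 11 (5 equiv), BHT (cat.), toluene, sealed tube, 160 °C
Reagents that add atoms: none
Why: Heating 10 should expel water from the hydrogen-bonded pair C4–OH/C5–CH2OH through a six-membered transition state and give the ortho-quinone methide 12, a 1-oxadiene made electron-poor by the aroyl group para to its carbonyl oxygen. 12 should be trapped by the electron-rich styrene 11 in an inverse-electron-demand hetero-Diels–Alder reaction, the established way to 2-arylchromans from thermally generated ortho-quinone methides and styrenes. The addition is concerted but asynchronous: the exocyclic methylene carbon bonds first to the unsubstituted alkene terminus while positive charge builds at the benzylic carbon, stabilised by the para tert-butoxy group, and the carbonyl oxygen then closes onto that carbon. This closes the one new ring, the six-membered dihydropyran, in a [4+2] mode and restores the aromaticity of ring A, which supplies the driving force. The polarity match fixes the regiochemistry as 2-aryl and not 3-aryl. The new stereocentre at C2 is formed without any controlling element, so 13 is racemic, which is of no consequence because step 9 removes the centre. The step also needs chemoselectivity between the two phenols: ionisation through the chelated C2–OH can only give a para-quinone methide that cannot cyclise and re-adds water, so the material should funnel through 12. The excess of 11, the radical inhibitor and moderate dilution should hold back styrene oligomerisation and condensation of 12 with a second molecule of 10.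

Step 9
Reactants: 13 rac-[4-(tert-butoxy)phenyl]{2-[4-(tert-butoxy)phenyl]-7-hydroxy-3,4-dihydro-2H-chromen-6-yl}methanone
Product: 14 [4-(tert-butoxy)phenyl](5-{3-[4-(tert-butoxy)phenyl]propyl}-2,4-dihydroxyphenyl)methanone
Conditions: H2 (3 atm), Pd(OH)2/C, EtOAc–EtOH, rt, stopped after uptake of one equivalent
Reagents that add atoms: none
Why: Hydrogenolysis of a cyclic benzyl aryl ether, the known opening of flavans to 1,3-diarylpropanes; the leaving group is a para-acyl phenoxide and the benzylic carbon carries an electron-rich aryl group, while the ketone is deactivated by the chelating ortho hydroxyl and two para oxygen donors. The racemic centre at C2 becomes a methylene group.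

Step 10
Reactants: 14 [4-(tert-butoxy)phenyl](5-{3-[4-(tert-butoxy)phenyl]propyl}-2,4-dihydroxyphenyl)methanone
Product: 15 [4-(tert-butoxy)phenyl](5-{3-[4-(tert-butoxy)phenyl]propyl}-2-hydroxy-4-methoxyphenyl)methanone
Conditions: MeI (1.1 equiv), K2CO3 (1.1 equiv), acetone, rt → 40 °C
Reagents that add atoms: iodomethane, CI
Why: Williamson methylation under limiting base; the C4 hydroxyl, para to the ketone, is the more acidic and the only unchelated phenol, whereas the C2 hydroxyl is held in a six-membered hydrogen bond to the carbonyl group and should not react with one equivalent of reagent.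

Step 11
Reactants: 15 [4-(tert-butoxy)phenyl](5-{3-[4-(tert-butoxy)phenyl]propyl}-2-hydroxy-4-methoxyphenyl)methanone
Product: 16 (2-hydroxy-5-[3-(4-hydroxyphenyl)propyl]-4-methoxyphenyl)(4-hydroxyphenyl)methanone
Conditions: TFA–CH2Cl2 (1:4), 0 °C → rt
Reagents that add atoms: none
Why: Acidolysis of aryl tert-butyl ethers by the E1 pathway with loss of isobutene; the aryl methyl ether, the diaryl ketone and the saturated chain are inert to trifluoroacetic acid at this temperature.

## Compound list

1 | 5-bromo-2,4-dihydroxybenzaldehyde | O=Cc1cc(Br)c(O)cc1O | starting material
2 | 5-bromo-2,4-bis(prop-2-en-1-yloxy)benzaldehyde | O=Cc1cc(Br)c(OCC=C)cc1OCC=C | intermediate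
3 | [5-bromo-2,4-bis(prop-2-en-1-yloxy)phenyl]methanol | OCc1cc(Br)c(OCC=C)cc1OCC=C | intermediate
4 | {[5-bromo-2,4-bis(prop-2-en-1-yloxy)phenyl]methoxy}(tert-butyl)dimethylsilane | CC(C)(C)[Si](C)(C)OCc1cc(Br)c(OCC=C)cc1OCC=C | intermediate
5 | 4-(tert-butoxy)benzaldehyde | CC(C)(C)Oc1ccc(C=O)cc1 | starting material
6 | [5-({[tert-butyl(dimethyl)silyl]oxy}methyl)-2,4-bis(prop-2-en-1-yloxy)phenyl]lithium | [Li]c1cc(CO[Si](C)(C)C(C)(C)C)c(OCC=C)cc1OCC=C | intermediate
7 | rac-[5-({[tert-butyl(dimethyl)silyl]oxy}methyl)-2,4-bis(prop-2-en-1-yloxy)phenyl][4-(tert-butoxy)phenyl]methanol (racemic at the carbinol carbon) | OC(c1ccc(OC(C)(C)C)cc1)c1cc(CO[Si](C)(C)C(C)(C)C)c(OCC=C)cc1OCC=C | intermediate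
8 | [5-({[tert-butyl(dimethyl)silyl]oxy}methyl)-2,4-bis(prop-2-en-1-yloxy)phenyl][4-(tert-butoxy)phenyl]methanone | O=C(c1ccc(OC(C)(C)C)cc1)c1cc(CO[Si](C)(C)C(C)(C)C)c(OCC=C)cc1OCC=C | intermediate
9 | [4-(tert-butoxy)phenyl][5-(hydroxymethyl)-2,4-bis(prop-2-en-1-yloxy)phenyl]methanone | O=C(c1ccc(OC(C)(C)C)cc1)c1cc(CO)c(OCC=C)cc1OCC=C | intermediate
10 | [4-(tert-butoxy)phenyl][2,4-dihydroxy-5-(hydroxymethyl)phenyl]methanone | OCc1cc(C(=O)c2ccc(OC(C)(C)C)cc2)c(O)cc1O | intermediate
11 | 1-(tert-butoxy)-4-ethenylbenzene | C=Cc1ccc(OC(C)(C)C)cc1 | starting material
12 | 4-[4-(tert-butoxy)benzoyl]-3-hydroxy-6-methylidenecyclohexa-2,4-dien-1-one | C=C1C=C(C(=O)c2ccc(OC(C)(C)C)cc2)C(O)=CC1=O | intermediate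
13 | rac-[4-(tert-butoxy)phenyl]{2-[4-(tert-butoxy)phenyl]-7-hydroxy-3,4-dihydro-2H-chromen-6-yl}methanone (racemic at C2) | O=C(c1ccc(OC(C)(C)C)cc1)c1cc2c(cc1O)OC(c1ccc(OC(C)(C)C)cc1)CC2 | intermediate
14 | [4-(tert-butoxy)phenyl](5-{3-[4-(tert-butoxy)phenyl]propyl}-2,4-dihydroxyphenyl)methanone | O=C(c1ccc(OC(C)(C)C)cc1)c1cc(CCCc2ccc(OC(C)(C)C)cc2)c(O)cc1O | intermediate
15 | [4-(tert-butoxy)phenyl](5-{3-[4-(tert-butoxy)phenyl]propyl}-2-hydroxy-4-methoxyphenyl)methanone | COc1cc(O)c(C(=O)c2ccc(OC(C)(C)C)cc2)cc1CCCc1ccc(OC(C)(C)C)cc1 | intermediate
16 | (2-hydroxy-5-[3-(4-hydroxyphenyl)propyl]-4-methoxyphenyl)(4-hydroxyphenyl)methanone | COc1cc(O)c(C(=O)c2ccc(O)cc2)cc1CCCc1ccc(O)cc1 | target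

## Step count and least certain steps

Total step count: 11. Longest linear sequence: 11 steps, from 1 to 16; 5 and 11 enter as commercial fragments in steps 4 and 8.

Step 8 (key step). Three processes may compete with the cycloaddition:
- loss of the tert-butyl groups by acidolysis at the temperature needed for dehydration, promoted by the acidic phenols;
- thermal oligomerisation of the styrene;
- attack of the nucleophilic C3 position of a second molecule of 10 on the quinone methide, which leads to diarylmethane oligomers.

The fallback generates the same quinone methide by base-induced 1,4-elimination at much lower temperature. It sets out from 9. Acetylation (Ac2O, pyridine, DMAP, CH2Cl2) should give {5-[4-(tert-butoxy)benzoyl]-2,4-bis(prop-2-en-1-yloxy)phenyl}methyl acetate F1. Neutral deallylation (Pd(PPh3)4, PhSiH3, CH2Cl2, rt) should give {5-[4-(tert-butoxy)benzoyl]-2,4-dihydroxyphenyl}methyl acetate F2. F2 is used at once with 11 and i-Pr2NEt in toluene at 60–80 °C, where the phenoxide expels acetate to form 12. The route is rejoined at 13.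

Step 9. The diaryl ketone may be reduced to the carbinol and on to the diarylmethane before the slower chroman C–O bond is cleaved, because a benzhydrol with ortho and para hydroxyl groups is itself hydrogenolysed easily. The fallback takes the over-reduction to completion and restores the ketone by oxidation. It sets out from 13.
- Exhaustive hydrogenation (H2 4 atm, Pd(OH)2/C, EtOH–AcOH, 50 °C) should give 4-{[4-(tert-butoxy)phenyl]methyl}-6-{3-[4-(tert-butoxy)phenyl]propyl}benzene-1,3-diol F3.
- Bis-allylation (allyl bromide, K2CO3, DMF) should give 1-{[4-(tert-butoxy)phenyl]methyl}-5-{3-[4-(tert-butoxy)phenyl]propyl}-2,4-bis(prop-2-en-1-yloxy)benzene F4.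
- DDQ in CH2Cl2–H2O should oxidise the doubly benzylic methylene group, the only one flanked by two oxygenated rings, to [4-(tert-butoxy)phenyl][5-{3-[4-(tert-butoxy)phenyl]propyl}-2,4-bis(prop-2-en-1-yloxy)phenyl]methanone F5.
- Deallylation as in step 7 (Pd(PPh3)4, morpholine, THF) rejoins the route at 14.

Step 10. With an excess of base or reagent the chelated C2 hydroxyl may also be methylated, or carbon alkylation may occur at C3 between the two oxygens. The fallback gives up selective alkylation and differentiates the oxygens by selective cleavage. It sets out from 14. Exhaustive methylation (excess MeI, K2CO3, DMF, 60 °C) should give [4-(tert-butoxy)phenyl](5-{3-[4-(tert-butoxy)phenyl]propyl}-2,4-dimethoxyphenyl)methanone F6. BCl3 in CH2Cl2 (−78 → 0 °C) should then cleave only the methyl ether ortho to the carbonyl group, through the boron chelate, together with both tert-butyl ethers. The route is rejoined at 16 without passing through 15.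

Step 7. Allyl transfer may stall at the mono-allyl stage. The liberated electron-rich phenoxide may also be allylated on carbon at C3 by the π-allyl palladium complex, and the amine may add to traces of quinone methide. The fallback removes the allyl groups by isomerisation and hydrolysis, without a π-allyl intermediate. It sets out from 9. Isomerisation with [Ir(cod)(PMePh2)2]PF6 (activated with H2, THF, rt) should give [4-(tert-butoxy)phenyl][5-(hydroxymethyl)-2,4-bis(prop-1-en-1-yloxy)phenyl]methanone F7 as a mixture of enol ether geometries. Hydrolysis with HgCl2 and HgO in acetone–water at rt rejoins the route at 10.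

## Further compounds

F1 | step 8 | {5-[4-(tert-butoxy)benzoyl]-2,4-bis(prop-2-en-1-yloxy)phenyl}methyl acetate | CC(=O)OCc1cc(C(=O)c2ccc(OC(C)(C)C)cc2)c(OCC=C)cc1OCC=C
F2 | step 8 | {5-[4-(tert-butoxy)benzoyl]-2,4-dihydroxyphenyl}methyl acetate | CC(=O)OCc1cc(C(=O)c2ccc(OC(C)(C)C)cc2)c(O)cc1O
F3 | step 9 | 4-{[4-(tert-butoxy)phenyl]methyl}-6-{3-[4-(tert-butoxy)phenyl]propyl}benzene-1,3-diol | Oc1cc(O)c(Cc2ccc(OC(C)(C)C)cc2)cc1CCCc1ccc(OC(C)(C)C)cc1
F4 | step 9 | 1-{[4-(tert-butoxy)phenyl]methyl}-5-{3-[4-(tert-butoxy)phenyl]propyl}-2,4-bis(prop-2-en-1-yloxy)benzene | C=CCOc1cc(OCC=C)c(Cc2ccc(OC(C)(C)C)cc2)cc1CCCc1ccc(OC(C)(C)C)cc1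
F5 | step 9 | [4-(tert-butoxy)phenyl][5-{3-[4-(tert-butoxy)phenyl]propyl}-2,4-bis(prop-2-en-1-yloxy)phenyl]methanone | O=C(c1ccc(OC(C)(C)C)cc1)c1cc(CCCc2ccc(OC(C)(C)C)cc2)c(OCC=C)cc1OCC=C
F6 | step 10 | [4-(tert-butoxy)phenyl](5-{3-[4-(tert-butoxy)phenyl]propyl}-2,4-dimethoxyphenyl)methanone | COc1cc(OC)c(C(=O)c2ccc(OC(C)(C)C)cc2)cc1CCCc1ccc(OC(C)(C)C)cc1
F7 | step 7 | [4-(tert-butoxy)phenyl][5-(hydroxymethyl)-2,4-bis(prop-1-en-1-yloxy)phenyl]methanone (mixture of enol ether geometries) | CC=COc1cc(OC=CC)c(C(=O)c2ccc(OC(C)(C)C)cc2)cc1CO
A1 | alternative 1 | 1-(benzyloxy)-4-{3-[4-(benzyloxy)phenyl]propyl}-2-iodo-5-methoxybenzene | COc1cc(OCc2ccccc2)c(I)cc1CCCc1ccc(OCc2ccccc2)cc1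
A2 | alternative 1 | [4-(benzyloxy)phenyl]boronic acid | OB(O)c1ccc(OCc2ccccc2)cc1
A3 | alternative 1 | carbon monoxide | [C-]#[O+]
A4 | alternative 1 | [2-(benzyloxy)-5-{3-[4-(benzyloxy)phenyl]propyl}-4-methoxyphenyl][4-(benzyloxy)phenyl]methanone | COc1cc(OCc2ccccc2)c(C(=O)c2ccc(OCc3ccccc3)cc2)cc1CCCc1ccc(OCc2ccccc2)cc1
A5 | alternative 2 | S-ethyl 5-(3-bromopropyl)-4-methoxy-2-(methoxymethoxy)benzenecarbothioate | CCSC(=O)c1cc(CCCBr)c(OC)cc1OCOC
A6 | alternative 2 | bromo[4-(methoxymethoxy)phenyl]zinc | COCOc1ccc([Zn]Br)cc1
A7 | alternative 2 | [4-methoxy-2-(methoxymethoxy)-5-{3-[4-(methoxymethoxy)phenyl]propyl}phenyl][4-(methoxymethoxy)phenyl]methanone | COCOc1ccc(CCCc2cc(C(=O)c3ccc(OCOC)cc3)c(OCOC)cc2OC)cc1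
A8 | alternative 3 | ({7-[4-(benzyloxy)phenyl]-1,3-dimethoxyhepta-1,3-dien-1-yl}oxy)trimethylsilane | COC(=CC(OC)=CCCCc1ccc(OCc2ccccc2)cc1)O[Si](C)(C)C
A9 | alternative 3 | 1-[4-(benzyloxy)phenyl]prop-2-yn-1-one | C#CC(=O)c1ccc(OCc2ccccc2)cc1
A10 | alternative 3 | [4-(benzyloxy)phenyl](5-{3-[4-(benzyloxy)phenyl]propyl}-2-hydroxy-4-methoxyphenyl)methanone | COc1cc(O)c(C(=O)c2ccc(OCc3ccccc3)cc2)cc1CCCc1ccc(OCc2ccccc2)cc1
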